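**Retrosynthetic overview**
1. Target 23 ⇐ Dieckmann closure of the tetronic acid ring from the (E)-enol propanoate 22 ⇐ E-selective olefination of aldehyde 17 with acyloxyphosphonate 21.
2. 17 ⇐ dienol 16 ⇐ one-pot hydrozirconation / trans-selective alkenylation / methylation joining alkynol 13 (C7 stereocentre from an Evans propargylation) to dibromoalkene 10.
3. 10 ⇐ bis-furan alcohol 8 (oxidation, dibromo-olefination).
4. Key step: 8 ⇐ skipped diynol 3 + two molecules of 4-phenyloxazole 4 by a double Diels–Alder/retro-Diels–Alder reaction that closes both furans in one operation.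
5. Ring order: the 3-substituted and the 3,4-disubstituted furan together (step 2), the tetronic acid last (step 11).

Assumption: the SMILES is read as the (5E)-ylidene (side chain cis to C4–OH), (S) at the methyl-bearing carbon and (E,E) in the diene; 4-phenyloxazole, (R)-4-benzyl-3-propanoyl-1,3-oxazolidin-2-one and ethyl glyoxylate (toluene solution) are taken as commercial.

**Step 1**
Reactants: 1 pent-4-yn-1-ol; 2 propargyl bromide (3-bromoprop-1-yne)
Product: 3 octa-4,7-diyn-1-ol
Conditions: CuI (20 mol %), NaI (20 mol %), K2CO3 (1.5 equiv), DMF, 23 °C; 1 in threefold excess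
Reagents that add atoms: none
Why: Copper-catalysed sp–sp3 coupling of a terminal alkyne with a propargylic halide (the standard skipped-diyne synthesis) joins the fragments under a base too weak to isomerise the 1,4-diyne, and the excess of 1 suppresses a second propargylation; no stereocentre.

**Step 2**
Reactants: 3 octa-4,7-diyn-1-ol; 4 4-phenyloxazole
Product: 8 3-[4-(furan-3-ylmethyl)furan-3-yl]propan-1-ol, via first oxazole cycloadduct 5 (not isolated), via 6-(furan-3-yl)hex-4-yn-1-ol 6 (not isolated), via second oxazole cycloadduct 7 (not isolated)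
Conditions: 4 (3 equiv), BHT (cat.), 1,2-dichlorobenzene, sealed tube, 210 °C, 24 h
Reagents that add atoms: none
Why: Each alkyne undergoes an oxazole–alkyne Diels–Alder reaction followed by retro-Diels–Alder loss of benzonitrile (Kondrat'eva-type furan synthesis), so the terminal alkyne gives the 3-substituted furan and the internal one the 3,4-disubstituted furan in the same operation, with no regiochemical issue because the alkyne carbons become C3/C4 and the oxazole C2–O–C5 unit supplies the unsubstituted α-positions; no stereocentre.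

**Step 3**
Reactants: 8 3-[4-(furan-3-ylmethyl)furan-3-yl]propan-1-ol
Product: 9 3-[4-(furan-3-ylmethyl)furan-3-yl]propanal
Conditions: Dess–Martin periodinane (1.2 equiv), CH2Cl2, 0 → 23 °C
Reagents that add atoms: none
Why: Dess–Martin oxidation stops at the aldehyde and tolerates the electron-rich furans.

**Step 4**
Reactants: 9 3-[4-(furan-3-ylmethyl)furan-3-yl]propanal
Product: 10 3-(4,4-dibromobut-3-en-1-yl)-4-(furan-3-ylmethyl)furan
Conditions: CBr4, PPh3, Zn dust (2 equiv each, premixed), CH2Cl2, 23 °C; then 9, 0 °C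
Reagents that add atoms: carbon tetrabromide, BrC(Br)(Br)Br
Why: Ramirez dibromo-olefination (first stage of the Corey–Fuchs sequence) converts the aldehyde with Ph3P=CBr2 into the 1,1-dibromoalkene whose CBr2 carbon will carry both C10 and the C11 methyl group.

**Step 5**
Reactants: 11 (R)-4-benzyl-3-propanoyl-1,3-oxazolidin-2-one; 2 propargyl bromide
Product: 12 (R)-4-benzyl-3-[(S)-2-methylpent-4-ynoyl]-1,3-oxazolidin-2-one
Conditions: NaN(SiMe3)2 (1.1 equiv), THF, −78 °C; then 2 (3 equiv), −78 → −45 °C
Reagents that add atoms: none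
Why: Evans asymmetric alkylation: the chelated (Z)-sodium enolate is shielded on one face by the benzyl group, so the bromide enters from the opposite face and the (R)-auxiliary sets the new centre as (S) (dr ≥ 95:5), which becomes C7 of the target.

**Step 6**
Reactants: 12 (R)-4-benzyl-3-[(S)-2-methylpent-4-ynoyl]-1,3-oxazolidin-2-one
Product: 13 (S)-2-methylpent-4-yn-1-ol
Conditions: LiBH4 (1.2 equiv), H2O (1.1 equiv), Et2O, 0 °C
Reagents that add atoms: none
Why: Reductive cleavage of the imide by LiBH4 releases the primary alcohol without touching the alkyne or the α-stereocentre and returns the auxiliary.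

**Step 7**
Reactants: 13 (S)-2-methylpent-4-yn-1-ol; 10 3-(4,4-dibromobut-3-en-1-yl)-4-(furan-3-ylmethyl)furan
Product: 16 (2S,4E,6E)-9-[4-(furan-3-ylmethyl)furan-3-yl]-2,6-dimethylnona-4,6-dien-1-ol, via alkenylzirconium alkoxide 14 (not isolated), via (Z)-bromodiene 15 (not isolated)
Conditions: 13, Cp2Zr(H)Cl (2.1 equiv), THF, 0 → 23 °C; then 10, ZnCl2 (20 mol %), PdCl2(DPEphos) (5 mol %), 23 °C; then ZnMe2 (2 equiv), Pd(P(t-Bu)3)2 (3 mol %), 23 °C; aq. NH4Cl
Reagents that add atoms: dimethylzinc, C[Zn]C
Why: Negishi tandem sequence: syn-hydrozirconation gives the (E)-alkenylzirconium, Pd-catalysed cross-coupling takes place only at the less hindered C–Br bond trans to the alkyl chain of 10, and the remaining bromide is methylated with retention under Pd(P(t-Bu)3)2, which fixes both diene double bonds as (E) without involving the stereocentre.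

**Step 8**
Reactants: 16 (2S,4E,6E)-9-[4-(furan-3-ylmethyl)furan-3-yl]-2,6-dimethylnona-4,6-dien-1-ol
Product: 17 (2S,4E,6E)-9-[4-(furan-3-ylmethyl)furan-3-yl]-2,6-dimethylnona-4,6-dienal
Conditions: Dess–Martin periodinane (1.3 equiv), pyridine (3 equiv), CH2Cl2, 0 °C; crude aldehyde used cold and at once
Reagents that add atoms: none
Why: Buffered Dess–Martin oxidation gives the α-methyl aldehyde without epimerisation or double-bond migration.

**Step 9**
Reactants: 18 diphenyl phosphite; 19 ethyl glyoxylate
Product: 21 ethyl 2-(diphenoxyphosphoryl)-2-(propanoyloxy)acetate (racemic), via α-hydroxyphosphonate 20 (not isolated)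
Conditions: 18, 19 (50 % in toluene), toluene, 80 °C, no base; then (EtCO)2O, pyridine, DMAP (cat.), 0 → 23 °C
Reagents that add atoms: propanoic anhydride, CCC(=O)OC(=O)CC
Why: Pudovik addition of the P–H bond to the very electrophilic glyoxylate carbonyl followed by O-acylation in the same flask gives the Ando-type reagent, and base-free addition avoids phospha-Brook rearrangement of the hydroxyphosphonate.

**Step 10**
Reactants: 17 (2S,4E,6E)-9-[4-(furan-3-ylmethyl)furan-3-yl]-2,6-dimethylnona-4,6-dienal; 21 ethyl 2-(diphenoxyphosphoryl)-2-(propanoyloxy)acetate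
Product: 22 ethyl (2E,4S,6E,8E)-11-[4-(furan-3-ylmethyl)furan-3-yl]-4,8-dimethyl-2-(propanoyloxy)undeca-2,6,8-trienoate
Conditions: 21 (1.2 equiv), KN(SiMe3)2 (1.15 equiv), 18-crown-6, THF, −78 °C; then 17, −78 → −40 °C
Reagents that add atoms: none
Why: Proposed new method: a Horner–Wadsworth–Emmons olefination with a diaryl (Ando-type) phosphonate bearing an α-acyloxy group, in which the electron-poor aryloxy groups make elimination from the kinetically favoured adduct fast so that the aldehyde substituent ends up cis to the ester and trans to the acyloxy group, i.e. the (2E)-enol ester; the closest known reactions are the Ando Z-selective olefination with α-substituted diaryl phosphonoacetates and the olefination of aldehydes with dialkyl 2-acyloxyphosphonoacetates, and the preformed, weakly basic phosphonate anion does not epimerise the α-centre.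

**Step 11**
Reactants: 22 ethyl (2E,4S,6E,8E)-11-[4-(furan-3-ylmethyl)furan-3-yl]-4,8-dimethyl-2-(propanoyloxy)undeca-2,6,8-trienoate
Product: 23 (5E)-5-[(2S,4E,6E)-9-[4-(furan-3-ylmethyl)furan-3-yl]-2,6-dimethylnona-4,6-dien-1-ylidene]-4-hydroxy-3-methylfuran-2(5H)-one
Conditions: LiN(SiMe3)2 (2.5 equiv), THF, −78 → −20 °C; cold 0.5 M HCl to pH 3; work-up and purification in the dark
Reagents that add atoms: none
Why: Dieckmann (intramolecular Claisen) condensation of the propanoate enolate onto the ethyl ester closes the 3-methyltetronic acid ring at −78 °C before ketene loss can compete, the enol-ester geometry is carried over unchanged into the exocyclic double bond (as in pulvinone syntheses from enol esters), and formation of the tetronate anion drives the reaction.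

**Compound list**
1 | pent-4-yn-1-ol | C#CCCCO | starting material
2 | propargyl bromide (3-bromoprop-1-yne) | C#CCBr | starting material
3 | octa-4,7-diyn-1-ol | C#CCC#CCCCO | intermediate
4 | 4-phenyloxazole | c1ccc(-c2cocn2)cc1 | starting material
5 | 6-(3-phenyl-7-oxa-2-azabicyclo[2.2.1]hepta-2,5-dien-6-yl)hex-4-yn-1-ol (first oxazole cycloadduct; racemic, one regioisomer drawn; not isolated) | OCCCC#CCC1=CC2OC1N=C2c1ccccc1 | intermediate
6 | 6-(furan-3-yl)hex-4-yn-1-ol (not isolated) | OCCCC#CCc1ccoc1 | intermediate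
7 | 3-[5-(furan-3-ylmethyl)-3-phenyl-7-oxa-2-azabicyclo[2.2.1]hepta-2,5-dien-6-yl]propan-1-ol (second oxazole cycloadduct; racemic, one regioisomer drawn; not isolated) | OCCCC1=C(Cc3ccoc3)C2OC1N=C2c1ccccc1 | intermediate
8 | 3-[4-(furan-3-ylmethyl)furan-3-yl]propan-1-ol | OCCCc1cocc1Cc1ccoc1 | intermediate
9 | 3-[4-(furan-3-ylmethyl)furan-3-yl]propanal | O=CCCc1cocc1Cc1ccoc1 | intermediate
10 | 3-(4,4-dibromobut-3-en-1-yl)-4-(furan-3-ylmethyl)furan | BrC(Br)=CCCc1cocc1Cc1ccoc1 | intermediate
11 | (R)-4-benzyl-3-propanoyl-1,3-oxazolidin-2-one | CCC(=O)N1[C@H](Cc2ccccc2)COC1=O | starting material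
12 | (R)-4-benzyl-3-[(S)-2-methylpent-4-ynoyl]-1,3-oxazolidin-2-one | C#CC[C@H](C)C(=O)N1[C@H](Cc2ccccc2)COC1=O | intermediate
13 | (S)-2-methylpent-4-yn-1-ol | C#CC[C@H](C)CO | intermediate
14 | (S,E)-alkenylzirconocene chloride of 13, oxygen bound to a second Cp2ZrCl unit (cyclopentadienyl rings drawn σ-bonded; not isolated) | Cl[Zr](OC[C@@H](C)C/C=C/[Zr](Cl)(C1C=CC=C1)C1C=CC=C1)(C1C=CC=C1)C1C=CC=C1 | intermediate
15 | (2S,4E,6Z)-6-bromo-9-[4-(furan-3-ylmethyl)furan-3-yl]-2-methylnona-4,6-dien-1-ol (present as its zirconium alkoxide, drawn as the alcohol; not isolated) | OC[C@@H](C)C/C=C/C(Br)=C/CCc1cocc1Cc1ccoc1 | intermediate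
16 | (2S,4E,6E)-9-[4-(furan-3-ylmethyl)furan-3-yl]-2,6-dimethylnona-4,6-dien-1-ol | OC[C@@H](C)C/C=C/C(C)=C/CCc1cocc1Cc1ccoc1 | intermediate
17 | (2S,4E,6E)-9-[4-(furan-3-ylmethyl)furan-3-yl]-2,6-dimethylnona-4,6-dienal | O=C[C@@H](C)C/C=C/C(C)=C/CCc1cocc1Cc1ccoc1 | intermediate
18 | diphenyl phosphite | O=[PH](Oc1ccccc1)Oc1ccccc1 | starting material
19 | ethyl glyoxylate | CCOC(=O)C=O | starting material
20 | ethyl 2-(diphenoxyphosphoryl)-2-hydroxyacetate (racemic; not isolated) | CCOC(=O)C(O)P(=O)(Oc1ccccc1)Oc1ccccc1 | intermediate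
21 | ethyl 2-(diphenoxyphosphoryl)-2-(propanoyloxy)acetate (racemic) | CCOC(=O)C(OC(=O)CC)P(=O)(Oc1ccccc1)Oc1ccccc1 | intermediate
22 | ethyl (2E,4S,6E,8E)-11-[4-(furan-3-ylmethyl)furan-3-yl]-4,8-dimethyl-2-(propanoyloxy)undeca-2,6,8-trienoate | CCOC(=O)/C(OC(=O)CC)=C\[C@@H](C)C/C=C/C(C)=C/CCc1cocc1Cc1ccoc1 | intermediate
23 | (5E)-5-[(2S,4E,6E)-9-[4-(furan-3-ylmethyl)furan-3-yl]-2,6-dimethylnona-4,6-dien-1-ylidene]-4-hydroxy-3-methylfuran-2(5H)-one | CC1=C(O)/C(=C\[C@@H](C)C/C=C/C(C)=C/CCc2cocc2Cc2ccoc2)OC1=O | target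

**Step count and risks**
Total: 11 steps. Longest linear sequence: 8 steps (1, 2, 3, 4, 7, 8, 10, 11).

The three steps most likely to fail:

Step 2 (double furan formation). The unactivated skipped diyne needs about 210 °C, where the doubly propargylic CH2 may isomerise or the diyne may polymerise before both cycloadditions are complete. The fallback sets out from 1 and comes back at 8, and activates both alkynes with a bridging ketone so that the double cycloaddition runs near 100 °C. Compound 1 is doubly deprotonated (n-BuLi, 2.1 equiv, THF, −78 °C) and formylated with DMF to 6-hydroxyhex-2-ynal F1. Addition of HC≡CMgBr gives octa-1,4-diyne-3,8-diol F2. MnO2 in CH2Cl2 oxidises only the bis-propargylic carbinol to 8-hydroxyocta-1,4-diyn-3-one F3. F3 takes up two molecules of 4 in toluene at 80–110 °C, again closing both furans in one operation, to give (furan-3-yl)[4-(3-hydroxypropyl)furan-3-yl]methanone F4. Wolff–Kishner reduction (N2H4·H2O, KOH, diethylene glycol, 190 °C) removes the ketone oxygen and gives 8.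

Step 9 (acyloxyphosphonate). The α-hydroxyphosphonate 20 can undergo phospha-Brook rearrangement to the phosphate, and aryloxy groups on phosphorus can exchange before acylation. The fallback sets out from 18 and comes back at 21, and never passes through a free hydroxyphosphonate. Compound 18 is P-alkylated with ethyl bromoacetate (Et3N, CH2Cl2, 0 °C) to ethyl 2-(diphenoxyphosphoryl)acetate F5. Diazo transfer (4-acetamidobenzenesulfonyl azide, DBU, MeCN, 0 °C) gives ethyl 2-diazo-2-(diphenoxyphosphoryl)acetate F6. Rh2(OAc)4-catalysed carbenoid O–H insertion into propanoic acid (CH2Cl2, 40 °C) gives 21.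

Step 10 (E-selective olefination). The kinetic preference for the (2E)-enol ester is an extrapolation, and the thermodynamically favoured (2Z)-isomer may dominate. The fallback sets out from 17 and comes back at 23 (it also replaces step 11), and fixes the geometry by a stereospecific elimination. Commercial 3-methyltetronic acid is O-methylated (Me2SO4, K2CO3, acetone) to 4-methoxy-3-methylfuran-2(5H)-one F7. Its C5 lithium dienolate (LiN(i-Pr)2, THF, −78 °C) adds to 17 to give the aldols 5-[(2S,4E,6E)-9-[4-(furan-3-ylmethyl)furan-3-yl]-1-hydroxy-2,6-dimethylnona-4,6-dien-1-yl]-4-methoxy-3-methylfuran-2(5H)-one F8. The like-configured pair (5R,1'R and 5S,1'S) is separated by chromatography and dehydrated by anti elimination (PPh3, DEAD, THF, 0 °C), which places the chain cis to C4 and gives (5E)-5-[(2S,4E,6E)-9-[4-(furan-3-ylmethyl)furan-3-yl]-2,6-dimethylnona-4,6-dien-1-ylidene]-4-methoxy-3-methylfuran-2(5H)-one F9. O-Demethylation (LiCl, DMF, 90 °C; cold dilute HCl) gives 23.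

**Further compounds**
F1 | step 2 | 6-hydroxyhex-2-ynal | O=CC#CCCCO
F2 | step 2 | octa-1,4-diyne-3,8-diol (racemic) | C#CC(O)C#CCCCO
F3 | step 2 | 8-hydroxyocta-1,4-diyn-3-one | C#CC(=O)C#CCCCO
F4 | step 2 | (furan-3-yl)[4-(3-hydroxypropyl)furan-3-yl]methanone | O=C(c1ccoc1)c1cocc1CCCO
F5 | step 9 | ethyl 2-(diphenoxyphosphoryl)acetate | CCOC(=O)CP(=O)(Oc1ccccc1)Oc1ccccc1
F6 | step 9 | ethyl 2-diazo-2-(diphenoxyphosphoryl)acetate | CCOC(=O)C(=[N+]=[N-])P(=O)(Oc1ccccc1)Oc1ccccc1
F7 | step 10 | 4-methoxy-3-methylfuran-2(5H)-one | COC1=C(C)C(=O)OC1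
F8 | step 10 | 5-[(2S,4E,6E)-9-[4-(furan-3-ylmethyl)furan-3-yl]-1-hydroxy-2,6-dimethylnona-4,6-dien-1-yl]-4-methoxy-3-methylfuran-2(5H)-one (mixture at C5 and C1'; the like pair is used) | COC1=C(C)C(=O)OC1C(O)[C@@H](C)C/C=C/C(C)=C/CCc1cocc1Cc1ccoc1
F9 | step 10 | (5E)-5-[(2S,4E,6E)-9-[4-(furan-3-ylmethyl)furan-3-yl]-2,6-dimethylnona-4,6-dien-1-ylidene]-4-methoxy-3-methylfuran-2(5H)-one | COC1=C(C)C(=O)O/C1=C/[C@@H](C)C/C=C/C(C)=C/CCc1cocc1Cc1ccoc1
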